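**Retrosynthetic overview**

- Target 19 is traced back, by dioxolane hydrolysis and ester saponification, to methyl salicylate 17, in which the side-chain ketone is masked as a ketal.
- The strategy rests on the benzene ring: C1 (CO2H) and C6 (CH2 side chain) are adjacent, and C2(OH)–C3H–C4(OMe)–C5H is a 1,3-dioxygenated four-carbon unit. That unit corresponds to a 1,1,3-trioxygenated butadiene; C1/C6 with their substituents correspond to a 2-alkynoate.
- The benzene ring is the only ring and is made in one operation: (4+2) cycloaddition of diene 14 with ynoate 9 forms C1–C2 and C5–C6, and loss of methanol aromatizes the adduct.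
- Ynoate 9 comes from dodecanoyl chloride via the Meldrum's acid β-keto ester, the ketal, the aldehyde and a Corey–Fuchs homologation with methoxycarbonylation. Diene 14 comes from methyl acetoacetate in two steps.

Key step: step 8

Remark: the target has no stereocentre. The geometry of the ketene acetal double bond of diene 14 is lost on aromatization and is drawn arbitrarily.

**Route**

Step 1
Reactants: 1 dodecanoyl chloride; 2 Meldrum's acid (2,2-dimethyl-1,3-dioxane-4,6-dione)
Product: 4 methyl 3-oxotetradecanoate, via acyl Meldrum's acid 3 (not isolated)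
Conditions: pyridine (2 equiv), CH2Cl2, 0 °C to rt; dilute HCl wash, concentrate; then MeOH, reflux
Reagents that add atoms: methanol, CO
Why: C-acylation of Meldrum's acid followed by methanolysis of the acyl Meldrum's acid with loss of acetone and CO2 is the standard Meldrum's acid route to β-keto esters.

Step 2
Reactants: 4 methyl 3-oxotetradecanoate
Product: 5 methyl 2-(2-undecyl-1,3-dioxolan-2-yl)acetate
Conditions: ethylene glycol (3 equiv), p-TsOH (cat.), toluene, reflux, Dean–Stark trap
Reagents that add atoms: ethylene glycol, OCCO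
Why: Acid-catalysed ketalization with azeotropic removal of water should protect the ketone selectively, the ester carbonyl being much less electrophilic.

Step 3
Reactants: 5 methyl 2-(2-undecyl-1,3-dioxolan-2-yl)acetate
Product: 6 2-(2-undecyl-1,3-dioxolan-2-yl)acetaldehyde
Conditions: i-Bu2AlH (1.05 equiv), CH2Cl2, −78 °C; MeOH quench at −78 °C, then aq. potassium sodium tartrate (KNaC4H4O6)
Reagents that add atoms: none
Why: Partial reduction of an ester with i-Bu2AlH at low temperature should stop at the aldehyde oxidation level, since chelation of aluminium by the neighbouring dioxolane oxygen prevents a second hydride transfer before the quench.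

Step 4
Reactants: 6 2-(2-undecyl-1,3-dioxolan-2-yl)acetaldehyde
Product: 7 2-(3,3-dibromoprop-2-en-1-yl)-2-undecyl-1,3-dioxolane
Conditions: CBr4 (2 equiv), PPh3 (4 equiv), Et3N (1 equiv), CH2Cl2, 0 °C
Reagents that add atoms: carbon tetrabromide, BrC(Br)(Br)Br
Why: This is the dibromo-olefination stage of the Corey–Fuchs reaction (Wittig reaction of Ph3P=CBr2); Et3N buffers adventitious HBr so that the dioxolane and the β-alkoxy aldehyde are not opened.

Step 5
Reactants: 7 2-(3,3-dibromoprop-2-en-1-yl)-2-undecyl-1,3-dioxolane
Product: 9 methyl 4-(2-undecyl-1,3-dioxolan-2-yl)but-2-ynoate, via lithium acetylide 8 (not isolated)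
Conditions: n-BuLi (2.1 equiv), THF, −78 °C; then ClCO2Me (1.5 equiv), −78 to −20 °C
Reagents that add atoms: methyl chloroformate, COC(=O)Cl
Why: In the second Corey–Fuchs stage, bromine–lithium exchange, 1,2-shift of the carbenoid and deprotonation should give the lithium acetylide, which is C-acylated by the chloroformate to the ynoate.

Step 6
Reactants: 10 methyl acetoacetate
Product: 12 methyl (E)-3-methoxybut-2-enoate, via dimethyl ketal 11 (not isolated)
Conditions: HC(OMe)3 (1.1 equiv), H2SO4 (cat.), rt; then distillation
Reagents that add atoms: trimethyl orthoformate, COC(OC)OC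
Why: Acid-catalysed ketalization of the ketone by the orthoformate and loss of methanol on distillation should give the conjugated enol ether as the more stable E isomer.

Step 7
Reactants: 12 methyl (E)-3-methoxybut-2-enoate
Product: 14 1,3-dimethoxy-1-(trimethylsilyloxy)buta-1,3-diene, via lithium dienolate 13 (not isolated)
Conditions: LiN(i-Pr)2 (1.1 equiv), THF, −78 °C; then Me3SiCl (1.2 equiv), −78 °C to rt; non-aqueous work-up (pentane, filtration), distillation
Reagents that add atoms: chlorotrimethylsilane, C[Si](C)(C)Cl
Why: Kinetic γ-deprotonation of the 3-methoxycrotonate and O-silylation of the resulting dienolate is the standard preparation of this silyl ketene acetal diene.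

Step 8
Reactants: 9 methyl 4-(2-undecyl-1,3-dioxolan-2-yl)but-2-ynoate; 14 1,3-dimethoxy-1-(trimethylsilyloxy)buta-1,3-diene (2.5 equiv)
Product: 17 methyl 2-hydroxy-4-methoxy-6-[(2-undecyl-1,3-dioxolan-2-yl)methyl]benzoate, via cyclohexadiene cycloadduct 15 (not isolated), via aryl trimethylsilyl ether 16 (not isolated)
Conditions: toluene, 110 °C, sealed tube; then 5% aq. citric acid, THF, 0 °C
Reagents that add atoms: none
Why: The electron-rich diene (HOMO) and the electron-poor ynoate (LUMO) should combine in an asynchronous normal-demand Diels–Alder reaction to give the cyclohexa-1,4-diene 15; ionization at its mixed-acetal carbon and loss of methanol and a ring proton give the aryl silyl ether 16, whose O–Si bond is cleaved in the mildly acidic work-up. The closest known reaction type is the cycloaddition of 1,1,3-trioxygenated butadienes with acetylenic esters to give resorcylates after aromatization. The benzene ring is closed intermolecularly in the (4+2) mode, C1–C2 and C5–C6 being formed in the same operation. No stereocentre persists, because the acetal carbon of 15 is transient and becomes planar on aromatization. Regioselectivity is required and follows from polarity matching: the CH2 terminus of the diene (largest HOMO coefficient) bonds to the β-carbon of the ynoate (largest LUMO coefficient), which places the side chain at C6 and the ester at C1 next to the C2 oxygen. Loss of methanol in preference to silanol is also required, and any adduct that survives the heating is expected to converge on the same phenol in the acidic work-up; the dioxolane is inert to the neutral thermal conditions and to brief cold citric acid.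

Step 9
Reactants: 17 methyl 2-hydroxy-4-methoxy-6-[(2-undecyl-1,3-dioxolan-2-yl)methyl]benzoate
Product: 18 2-hydroxy-4-methoxy-6-[(2-undecyl-1,3-dioxolan-2-yl)methyl]benzoic acid
Conditions: KOH (4 M aq., excess), DMSO, 80 °C; then 1 M HCl to pH 3 at 0 °C, immediate extraction
Reagents that add atoms: potassium hydroxide, [K+].[OH-]
Why: Saponification of the doubly ortho-substituted salicylate should proceed under forcing basic conditions, to which the ketal, the aryl ether and the carboxylate are inert; cold acidification avoids decarboxylation.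

Step 10
Reactants: 18 2-hydroxy-4-methoxy-6-[(2-undecyl-1,3-dioxolan-2-yl)methyl]benzoic acid
Product: 19 2-hydroxy-4-methoxy-6-(2-oxotridecyl)benzoic acid (target)
Conditions: 1 M aq. HCl, THF, rt
Reagents that add atoms: water, O
Why: Acid-catalysed hydrolysis of the dioxolane should release the ketone at room temperature, where decarboxylation and cyclodehydration to the isocoumarin are not expected.

**Compound list**

1 | dodecanoyl chloride | CCCCCCCCCCCC(=O)Cl | starting material
2 | Meldrum's acid (2,2-dimethyl-1,3-dioxane-4,6-dione) | CC1(C)OC(=O)CC(=O)O1 | starting material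
3 | 5-(1-hydroxydodecylidene)-2,2-dimethyl-1,3-dioxane-4,6-dione (acyl Meldrum's acid) | CCCCCCCCCCCC(O)=C1C(=O)OC(C)(C)OC1=O | intermediate (not isolated)
4 | methyl 3-oxotetradecanoate | CCCCCCCCCCCC(=O)CC(=O)OC | intermediate
5 | methyl 2-(2-undecyl-1,3-dioxolan-2-yl)acetate | CCCCCCCCCCCC1(CC(=O)OC)OCCO1 | intermediate
6 | 2-(2-undecyl-1,3-dioxolan-2-yl)acetaldehyde | CCCCCCCCCCCC1(CC=O)OCCO1 | intermediate
7 | 2-(3,3-dibromoprop-2-en-1-yl)-2-undecyl-1,3-dioxolane | CCCCCCCCCCCC1(CC=C(Br)Br)OCCO1 | intermediate
8 | lithium 3-(2-undecyl-1,3-dioxolan-2-yl)prop-1-yn-1-ide (lithium acetylide) | CCCCCCCCCCCC1(CC#C[Li])OCCO1 | intermediate (not isolated)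
9 | methyl 4-(2-undecyl-1,3-dioxolan-2-yl)but-2-ynoate | CCCCCCCCCCCC1(CC#CC(=O)OC)OCCO1 | intermediate
10 | methyl acetoacetate | CC(=O)CC(=O)OC | starting material
11 | methyl 3,3-dimethoxybutanoate (dimethyl ketal) | CC(OC)(OC)CC(=O)OC | intermediate (not isolated)
12 | methyl (E)-3-methoxybut-2-enoate | CO/C(C)=C/C(=O)OC | intermediate
13 | lithium 1,3-dimethoxybuta-1,3-dien-1-olate (lithium dienolate) | C=C(OC)C=C(OC)O[Li] | intermediate (not isolated)
14 | 1,3-dimethoxy-1-(trimethylsilyloxy)buta-1,3-diene | COC(=C)/C=C(\OC)O[Si](C)(C)C | intermediate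
15 | methyl 4,6-dimethoxy-6-(trimethylsilyloxy)-2-[(2-undecyl-1,3-dioxolan-2-yl)methyl]cyclohexa-1,4-diene-1-carboxylate (racemic) | CCCCCCCCCCCC1(CC2=C(C(=O)OC)C(OC)(O[Si](C)(C)C)C=C(OC)C2)OCCO1 | intermediate (not isolated)
16 | methyl 4-methoxy-2-(trimethylsilyloxy)-6-[(2-undecyl-1,3-dioxolan-2-yl)methyl]benzoate | CCCCCCCCCCCC1(Cc2cc(OC)cc(O[Si](C)(C)C)c2C(=O)OC)OCCO1 | intermediate (not isolated)
17 | methyl 2-hydroxy-4-methoxy-6-[(2-undecyl-1,3-dioxolan-2-yl)methyl]benzoate | CCCCCCCCCCCC1(Cc2cc(OC)cc(O)c2C(=O)OC)OCCO1 | intermediate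
18 | 2-hydroxy-4-methoxy-6-[(2-undecyl-1,3-dioxolan-2-yl)methyl]benzoic acid | CCCCCCCCCCCC1(Cc2cc(OC)cc(O)c2C(=O)O)OCCO1 | intermediate
19 | 2-hydroxy-4-methoxy-6-(2-oxotridecyl)benzoic acid | CCCCCCCCCCCC(=O)Cc1cc(OC)cc(O)c1C(=O)O | target

**Step count and risks**

Total step count: 10 (steps 1–5 to the ynoate, steps 6–7 to the diene, steps 8–10 in common).
Longest linear sequence: 8 steps (1, 2, 3, 4, 5, 8, 9, 10).

Steps most likely to fail:

1. Step 8. The cycloaddition may be slow at the β-carbon, which carries a neopentyl-type substituent, while the diene decays thermally. Trimethylsilanol may also be lost in place of methanol during aromatization, which would leave the C2 oxygen methylated. The fallback sets out from 1 and comes back at 17, building the arene by lateral metalation instead of cycloaddition. Compound 1 is converted with N,O-dimethylhydroxylamine hydrochloride and pyridine (CH2Cl2, 0 °C) into N-methoxy-N-methyldodecanamide F1. Commercial methyl 2,4-dimethoxy-6-methylbenzoate (COC(=O)c1c(C)cc(OC)cc1OC) is lithiated at the benzylic methyl group with LiN(i-Pr)2 (2 equiv, THF, −78 °C) and acylated with F1 to give methyl 2,4-dimethoxy-6-(2-oxotridecyl)benzoate F2. BCl3 (CH2Cl2, −78 to 0 °C) should cleave only the methyl ether chelated to the ester carbonyl, giving methyl 2-hydroxy-4-methoxy-6-(2-oxotridecyl)benzoate F3. Ketalization with ethylene glycol (HC(OEt)3, cat. p-TsOH, rt) then gives 17.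

2. Step 9. Hydroxide attack on the doubly ortho-substituted, phenoxide-deactivated ester may be very slow, and the salicylic acid may decarboxylate during acidification. The fallback sets out from 7 and comes back at 18, releasing the acid by hydrogenolysis instead of acyl substitution. Lithium acetylide 8, generated from 7 as in step 5, is trapped with benzyl chloroformate to give benzyl 4-(2-undecyl-1,3-dioxolan-2-yl)but-2-ynoate F4. Cycloaddition of F4 with 14 under the conditions of step 8 should pass through benzyl 4,6-dimethoxy-6-(trimethylsilyloxy)-2-[(2-undecyl-1,3-dioxolan-2-yl)methyl]cyclohexa-1,4-diene-1-carboxylate F5 and benzyl 4-methoxy-2-(trimethylsilyloxy)-6-[(2-undecyl-1,3-dioxolan-2-yl)methyl]benzoate F6 to benzyl 2-hydroxy-4-methoxy-6-[(2-undecyl-1,3-dioxolan-2-yl)methyl]benzoate F7. Hydrogenolysis (H2, palladium on carbon (Pd/C), EtOAc, rt) cleaves the benzyl ester under neutral conditions and gives 18.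

3. Step 4. The dioxolane may open, or the β-alkoxy aldehyde may undergo β-elimination, under the phosphine/CBr4 conditions; the same elimination threatens the carbenoid stage of step 5. The fallback sets out from 6 and comes back at 9, using a one-carbon diazo homologation. Seyferth–Gilbert homologation of 6 with the Ohira–Bestmann reagent (dimethyl (1-diazo-2-oxopropyl)phosphonate, K2CO3, MeOH, 0 °C to rt) gives 2-(prop-2-yn-1-yl)-2-undecyl-1,3-dioxolane F8. Deprotonation with n-BuLi (1.05 equiv, THF, −78 °C) gives acetylide 8, and methyl chloroformate then gives 9.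

**Further compounds**

F1 | step 8 | N-methoxy-N-methyldodecanamide | CCCCCCCCCCCC(=O)N(C)OC
F2 | step 8 | methyl 2,4-dimethoxy-6-(2-oxotridecyl)benzoate | CCCCCCCCCCCC(=O)Cc1cc(OC)cc(OC)c1C(=O)OC
F3 | step 8 | methyl 2-hydroxy-4-methoxy-6-(2-oxotridecyl)benzoate | CCCCCCCCCCCC(=O)Cc1cc(OC)cc(O)c1C(=O)OC
F4 | step 9 | benzyl 4-(2-undecyl-1,3-dioxolan-2-yl)but-2-ynoate | CCCCCCCCCCCC1(CC#CC(=O)OCc2ccccc2)OCCO1
F5 | step 9 | benzyl 4,6-dimethoxy-6-(trimethylsilyloxy)-2-[(2-undecyl-1,3-dioxolan-2-yl)methyl]cyclohexa-1,4-diene-1-carboxylate | CCCCCCCCCCCC1(CC2=C(C(=O)OCc3ccccc3)C(OC)(O[Si](C)(C)C)C=C(OC)C2)OCCO1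
F6 | step 9 | benzyl 4-methoxy-2-(trimethylsilyloxy)-6-[(2-undecyl-1,3-dioxolan-2-yl)methyl]benzoate | CCCCCCCCCCCC1(Cc2cc(OC)cc(O[Si](C)(C)C)c2C(=O)OCc2ccccc2)OCCO1
F7 | step 9 | benzyl 2-hydroxy-4-methoxy-6-[(2-undecyl-1,3-dioxolan-2-yl)methyl]benzoate | CCCCCCCCCCCC1(Cc2cc(OC)cc(O)c2C(=O)OCc2ccccc2)OCCO1
F8 | step 4 | 2-(prop-2-yn-1-yl)-2-undecyl-1,3-dioxolane | CCCCCCCCCCCC1(CC#C)OCCO1
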